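**Plan**

1. Retrosynthesis: the eighteen methyl ethers come off last. Rings C, E and G are each cut at their C1–C6 bond, which unravels the benzene ring into a 4-aryloxy-6-(aryloxymethyl)-2-pyranone. Each pyranone is cut at its CH2–O bond (Mitsunobu) and its C4–O bond (addition–elimination). Only the ring A–O–ring B ether is cut as an aryl C–O bond (Ullmann).
2. Enabling feature (rings lettered A to H from the 3,5-dihydroxyphenoxy end): ring C, like rings E and G, is a phloroglucinol ring (oxygens on C2, C4, C6) that carries the preceding ring's oxygen on C1, between the C2 and C6 hydroxyls, and the following ring's oxygen on C4. Its six carbons map onto pyranone C2–C6 plus the exocyclic CH2, a triketide chain that can hold both aryloxy groups before the benzene ring exists.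
3. Fragments: the ring A–B phenol (Ullmann coupling, Dakin oxidation), the benzyl-protected ring D/F phenol (formylation, benzylation, Dakin oxidation) and two 4-aryloxy-6-(hydroxymethyl)-2-pyranones. The oxygenated CH2 is built in from a glycolate ester, because a 6-methyl group could not be brominated without attack on the electron-rich aryl ethers.
4. Assembly: rings arise in the order C, E, G. Each cycle is Mitsunobu etherification, Mg(OMe)2 lactone opening with Claisen closure, O-methylation, and hydrogenolysis of the benzyl ether that masks the next phenol. BBr3 then frees all twenty hydroxyls.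
5. Stereochemistry: the target is achiral and has no stereocentre. The only stereochemical element on the way is the E enoate of the open-chain intermediates, inherited from the pyranone ring.

Key step: step 13

Remark: in the names below, C1 of rings B, D and F carries the oxygen toward ring A and C2 the oxygen toward ring H; C1 of rings C, E and G carries the oxygen toward ring A and C4 the oxygen toward ring H. Mg(OMe)2 is taken as its commercial methanol solution.

**Route**

Step 1
Reactants: 1 3,5-dimethoxyphenol; 2 2-bromo-3,4,5-trimethoxybenzaldehyde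
Product: 3 2-(3,5-dimethoxyphenoxy)-3,4,5-trimethoxybenzaldehyde
Conditions: CuI (10 mol %), N,N-dimethylglycine hydrochloride (30 mol %), Cs2CO3, 1,4-dioxane, 100 °C
Reagents that add atoms: none
Why: Copper-catalysed Ullmann diaryl ether coupling, in which the ortho-formyl group activates the C–Br bond and the unhindered phenoxide of 1 is a good partner.

Step 2
Reactants: 3 2-(3,5-dimethoxyphenoxy)-3,4,5-trimethoxybenzaldehyde
Product: 5 2-(3,5-dimethoxyphenoxy)-3,4,5-trimethoxyphenol, via aryl formate 4 (not isolated)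
Conditions: mCPBA, CH2Cl2, 0 °C to rt; aq. NaHCO3 wash; then cat. K2CO3, MeOH, rt
Reagents that add atoms: mCPBA, O=C(OO)c1cccc(Cl)c1
Why: Baeyer–Villiger (Dakin-type) oxidation of an electron-rich benzaldehyde, in which the oxygen-rich aryl group migrates in preference to hydride and mild methanolysis of the formate frees the phenol.

Step 3
Reactants: 6 3,4,5-trimethoxyphenol
Product: 7 6-hydroxy-2,3,4-trimethoxybenzaldehyde
Conditions: MgCl2, Et3N, paraformaldehyde, MeCN, reflux; aq. HCl work-up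
Reagents that add atoms: paraformaldehyde (formaldehyde source), C=O
Why: Magnesium phenoxide-directed ortho-formylation of a phenol with formaldehyde (a second equivalent accepts hydride), and both ortho positions of 6 are equivalent so a single regioisomer should form.

Step 4
Reactants: 7 6-hydroxy-2,3,4-trimethoxybenzaldehyde
Product: 8 6-(benzyloxy)-2,3,4-trimethoxybenzaldehyde
Conditions: BnBr, K2CO3, DMF, 60 °C
Reagents that add atoms: benzyl bromide, BrCc1ccccc1
Why: Williamson etherification, for which K2CO3 in warm DMF is enough to alkylate the hydrogen-bonded salicylaldehyde hydroxyl.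

Step 5
Reactants: 8 6-(benzyloxy)-2,3,4-trimethoxybenzaldehyde
Product: 10 6-(benzyloxy)-2,3,4-trimethoxyphenol, via aryl formate 9 (not isolated)
Conditions: mCPBA, CH2Cl2, 0 °C to rt; aq. NaHCO3 wash; then cat. K2CO3, MeOH, rt
Reagents that add atoms: mCPBA, O=C(OO)c1cccc(Cl)c1
Why: Baeyer–Villiger (Dakin-type) oxidation, in which the aryl group flanked by two oxygens migrates readily and the benzyl ether is inert to the peracid.

Step 6
Reactants: 11 methyl acetoacetate; 12 methyl 2-[(tert-butyldimethylsilyl)oxy]acetate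
Product: 14 6-{[(tert-butyldimethylsilyl)oxy]methyl}-4-hydroxy-2H-pyran-2-one, via 3,5-dioxohexanoate 13 (not isolated)
Conditions: 11 (2.2 equiv), NaH then n-BuLi, THF, 0 °C; 12, 0 °C to rt; aq. HCl; then DBU, toluene, 110 °C on the crude material
Reagents that add atoms: none
Why: Claisen acylation of the acetoacetate dianion at its terminal carbon by ester 12, then base-mediated lactonisation of the 3,5-dioxo ester through its C5 enol, the standard entry to 6-substituted 4-hydroxy-2-pyranones, with the silyl ether stable to both stages.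

Step 7
Reactants: 14 6-{[(tert-butyldimethylsilyl)oxy]methyl}-4-hydroxy-2H-pyran-2-one
Product: 15 6-{[(tert-butyldimethylsilyl)oxy]methyl}-2-oxo-2H-pyran-4-yl 4-methylbenzenesulfonate
Conditions: TsCl, Et3N, CH2Cl2, 0 °C
Reagents that add atoms: 4-methylbenzenesulfonyl chloride, Cc1ccc(cc1)S(Cl)(=O)=O
Why: O-Sulfonylation of the acidic vinylogous acid hydroxyl under buffered conditions that leave the silyl ether intact.

Step 8
Reactants: 15 6-{[(tert-butyldimethylsilyl)oxy]methyl}-2-oxo-2H-pyran-4-yl 4-methylbenzenesulfonate; 10 6-(benzyloxy)-2,3,4-trimethoxyphenol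
Product: 16 4-[6-(benzyloxy)-2,3,4-trimethoxyphenoxy]-6-{[(tert-butyldimethylsilyl)oxy]methyl}-2H-pyran-2-one
Conditions: Cs2CO3, MeCN, rt to 50 °C
Reagents that add atoms: none
Why: Nucleophilic vinylic substitution by addition–elimination at C4 of a vinylogous acyl sulfonate, where the hindered phenoxide should prefer the open trigonal C4 to the sulfonyl sulfur, as amines, thiolates and phenoxides do with 4-sulfonyloxy- and 4-halo-2-pyranones.

Step 9
Reactants: 16 4-[6-(benzyloxy)-2,3,4-trimethoxyphenoxy]-6-{[(tert-butyldimethylsilyl)oxy]methyl}-2H-pyran-2-one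
Product: 17 4-[6-(benzyloxy)-2,3,4-trimethoxyphenoxy]-6-(hydroxymethyl)-2H-pyran-2-one
Conditions: HF·pyridine, THF, 0 °C to rt
Reagents that add atoms: none
Why: Fluoride-mediated desilylation under mildly acidic conditions that spare the lactone, the aryl vinyl ether and the benzyl ether.

Step 10
Reactants: 15 6-{[(tert-butyldimethylsilyl)oxy]methyl}-2-oxo-2H-pyran-4-yl 4-methylbenzenesulfonate; 18 2,4,6-trimethoxyphenol
Product: 19 6-{[(tert-butyldimethylsilyl)oxy]methyl}-4-(2,4,6-trimethoxyphenoxy)-2H-pyran-2-one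
Conditions: Cs2CO3, MeCN, rt to 50 °C
Reagents that add atoms: none
Why: The same addition–elimination at C4 of the vinylogous acyl sulfonate as in step 8, here with the phenoxide that becomes ring H.

Step 11
Reactants: 19 6-{[(tert-butyldimethylsilyl)oxy]methyl}-4-(2,4,6-trimethoxyphenoxy)-2H-pyran-2-one
Product: 20 6-(hydroxymethyl)-4-(2,4,6-trimethoxyphenoxy)-2H-pyran-2-one
Conditions: HF·pyridine, THF, 0 °C to rt
Reagents that add atoms: none
Why: Fluoride-mediated desilylation, as in step 9.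

Step 12
Reactants: 5 2-(3,5-dimethoxyphenoxy)-3,4,5-trimethoxyphenol; 17 4-[6-(benzyloxy)-2,3,4-trimethoxyphenoxy]-6-(hydroxymethyl)-2H-pyran-2-one
Product: 21 4-[6-(benzyloxy)-2,3,4-trimethoxyphenoxy]-6-{[2-(3,5-dimethoxyphenoxy)-3,4,5-trimethoxyphenoxy]methyl}-2H-pyran-2-one
Conditions: PPh3, DIAD (added last), THF, 0 °C to rt
Reagents that add atoms: none
Why: Mitsunobu etherification, in which the primary alcohol is activated as its oxyphosphonium salt and displaced (SN2) by the phenoxide of 5 under neutral conditions that leave the aryloxypyranone untouched.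

Step 13
Reactants: 21 4-[6-(benzyloxy)-2,3,4-trimethoxyphenoxy]-6-{[2-(3,5-dimethoxyphenoxy)-3,4,5-trimethoxyphenoxy]methyl}-2H-pyran-2-one
Product: 23 5-[6-(benzyloxy)-2,3,4-trimethoxyphenoxy]-2-[2-(3,5-dimethoxyphenoxy)-3,4,5-trimethoxyphenoxy]benzene-1,3-diol (ring A–B–C–D tetramer; ring C diol), via ring-opened keto ester 22 (not isolated)
Conditions: Mg(OMe)2 (5 equiv), MeOH–THF, reflux; then aq. HCl
Reagents that add atoms: none
Why: Proposed new method: Mg(OMe)2 should deliver methoxide to the magnesium-bound lactone carbonyl of 21 and open the ring to the magnesium enolate of keto ester 22, whose enoate keeps the E geometry of the ring so that the ester stays cis to the ketone arm; proton exchange in methanol then gives the enolate at the aryloxymethyl carbon (C6 of 22), which adds to the ester carbonyl (C1 of 22), loses methoxide and tautomerises to the aromatic magnesium bis-phenoxide, an irreversible sink. The closest known reaction types are the Mg(OMe)2-induced opening of 6-(acylmethyl)-4-hydroxy-2-pyranones with Claisen or aldol closure to acylphloroglucinols and resorcylates, and the Dieckmann-type cyclisation of 3,5-dioxohexanoate esters to phloroglucinol; not shown so far are a nucleophilic carbon activated by only one ketone and an aryloxy group, and an aryloxy-substituted enoate as acceptor. Ring C closes in a 6-(enolendo)-exo-trig Claisen (Dieckmann) mode that forms its C1–C6 bond. No stereocentre is formed. The step needs methoxide to attack the lactone carbonyl and not pyranone C4 (which would expel the ring D phenoxide), which magnesium coordination at the carbonyl and the two ortho substituents of ring D flanking C4 should secure; it also needs carbon–carbon closure through the aryloxymethyl enolate, which is the only enolate able to reach the ester through a six-membered transition state, since the more acidic C4 methylene of 22 could close only a four-membered ring and O-attack merely regenerates 21 reversibly.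

Step 14
Reactants: 23 ring A–B–C–D tetramer with ring C diol
Product: 24 ring A–B–C–D tetramer benzyl ether (23 with both ring C hydroxyls methylated)
Conditions: MeI, K2CO3, DMF, rt
Reagents that add atoms: iodomethane, CI
Why: Williamson O-methylation of the two ring C phenols, so that only the ring D oxygen is free in the next cycle.

Step 15
Reactants: 24 ring A–B–C–D tetramer benzyl ether
Product: 25 ring A–B–C–D tetramer phenol (free hydroxyl on ring D C2; all other oxygens methylated)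
Conditions: H2 (1 atm), Pd/C, EtOAc–MeOH, rt
Reagents that add atoms: none
Why: Catalytic hydrogenolysis of the aryl benzyl ether, to which aryl methyl ethers and diaryl ethers are inert.

Step 16
Reactants: 25 ring A–B–C–D tetramer phenol; 17 4-[6-(benzyloxy)-2,3,4-trimethoxyphenoxy]-6-(hydroxymethyl)-2H-pyran-2-one
Product: 26 second pyranone: 4-[6-(benzyloxy)-2,3,4-trimethoxyphenoxy]-6-(aryloxymethyl)-2H-pyran-2-one whose aryloxy group is the ring D C2 oxygen of 25
Conditions: PPh3, DIAD (added last), THF, 0 °C to rt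
Reagents that add atoms: none
Why: Mitsunobu etherification of the single free phenol of 25 with the primary alcohol of 17, as in step 12.

Step 17
Reactants: 26 second pyranone
Product: 28 ring A–F hexamer (ring E diol; ring F C2 benzyl ether), via ring-opened keto ester 27 (not isolated)
Conditions: Mg(OMe)2 (5 equiv), MeOH–THF, reflux; then aq. HCl
Reagents that add atoms: none
Why: Proposed new method: the same Mg(OMe)2 lactone opening and 6-(enolendo)-exo-trig Claisen closure as in step 13 (methoxide attack at the lactone carbonyl, enolisation toward the aryloxymethyl carbon, attack on the ester, aromatisation), here closing ring E between rings D and F, the closest known reaction type being the Mg(OMe)2-mediated opening of 6-(acylmethyl)-4-hydroxy-2-pyranones with Claisen closure to acylphloroglucinols.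

Step 18
Reactants: 28 ring A–F hexamer with ring E diol
Product: 29 ring A–F hexamer benzyl ether (28 with both ring E hydroxyls methylated)
Conditions: MeI, K2CO3, DMF, rt
Reagents that add atoms: iodomethane, CI
Why: Williamson O-methylation of the two ring E phenols, as in step 14.

Step 19
Reactants: 29 ring A–F hexamer benzyl ether
Product: 30 ring A–F hexamer phenol (free hydroxyl on ring F C2; all other oxygens methylated)
Conditions: H2 (1 atm), Pd/C, EtOAc–MeOH, rt
Reagents that add atoms: none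
Why: Catalytic hydrogenolysis of the aryl benzyl ether, as in step 15.

Step 20
Reactants: 30 ring A–F hexamer phenol; 20 6-(hydroxymethyl)-4-(2,4,6-trimethoxyphenoxy)-2H-pyran-2-one
Product: 31 third pyranone: 6-(aryloxymethyl)-4-(2,4,6-trimethoxyphenoxy)-2H-pyran-2-one whose aryloxy group is the ring F C2 oxygen of 30
Conditions: PPh3, DIAD (added last), THF, 0 °C to rt
Reagents that add atoms: none
Why: Mitsunobu etherification of the single free phenol of 30 with the primary alcohol of 20, as in step 12.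

Step 21
Reactants: 31 third pyranone
Product: 33 ring A–H octamer (ring G diol; eighteen methyl ethers), via ring-opened keto ester 32 (not isolated)
Conditions: Mg(OMe)2 (5 equiv), MeOH–THF, reflux; then aq. HCl
Reagents that add atoms: none
Why: Proposed new method: the same Mg(OMe)2 lactone opening and 6-(enolendo)-exo-trig Claisen closure as in step 13, here closing ring G between ring F and the 2,4,6-trimethoxyphenyl ring H, the closest known reaction type being the Mg(OMe)2-mediated opening of 6-(acylmethyl)-4-hydroxy-2-pyranones with Claisen closure to acylphloroglucinols.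

Step 22
Reactants: 33 ring A–H octamer with ring G diol
Product: 34 CNP0319661.0
Conditions: BBr3 (large excess), CH2Cl2, −78 °C to rt, under argon; then H2O
Reagents that add atoms: none
Why: Lewis acid O-demethylation, in which bromide attacks the methyl group of each boron-complexed aryl methyl ether while the diaryl ether bonds, which offer no sp3 carbon, are retained.

**Compound list**

1 | 3,5-dimethoxyphenol | COc1cc(O)cc(OC)c1 | starting material
2 | 2-bromo-3,4,5-trimethoxybenzaldehyde | COc1cc(C=O)c(Br)c(OC)c1OC | starting material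
3 | 2-(3,5-dimethoxyphenoxy)-3,4,5-trimethoxybenzaldehyde | COc1cc(OC)cc(Oc2c(C=O)cc(OC)c(OC)c2OC)c1 | intermediate
4 | 2-(3,5-dimethoxyphenoxy)-3,4,5-trimethoxyphenyl formate (not isolated) | COc1cc(OC)cc(Oc2c(OC=O)cc(OC)c(OC)c2OC)c1 | intermediate
5 | 2-(3,5-dimethoxyphenoxy)-3,4,5-trimethoxyphenol (ring A–B phenol) | COc1cc(OC)cc(Oc2c(O)cc(OC)c(OC)c2OC)c1 | intermediate
6 | 3,4,5-trimethoxyphenol | COc1cc(O)cc(OC)c1OC | starting material
7 | 6-hydroxy-2,3,4-trimethoxybenzaldehyde | COc1cc(O)c(C=O)c(OC)c1OC | intermediate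
8 | 6-(benzyloxy)-2,3,4-trimethoxybenzaldehyde | COc1cc(OCc2ccccc2)c(C=O)c(OC)c1OC | intermediate
9 | 6-(benzyloxy)-2,3,4-trimethoxyphenyl formate (not isolated) | COc1cc(OCc2ccccc2)c(OC=O)c(OC)c1OC | intermediate
10 | 6-(benzyloxy)-2,3,4-trimethoxyphenol | COc1cc(OCc2ccccc2)c(O)c(OC)c1OC | intermediate
11 | methyl acetoacetate | COC(=O)CC(C)=O | starting material
12 | methyl 2-[(tert-butyldimethylsilyl)oxy]acetate | COC(=O)CO[Si](C)(C)C(C)(C)C | starting material
13 | methyl 6-[(tert-butyldimethylsilyl)oxy]-3,5-dioxohexanoate (not isolated) | COC(=O)CC(=O)CC(=O)CO[Si](C)(C)C(C)(C)C | intermediate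
14 | 6-{[(tert-butyldimethylsilyl)oxy]methyl}-4-hydroxy-2H-pyran-2-one | O=C1C=C(O)C=C(CO[Si](C)(C)C(C)(C)C)O1 | intermediate
15 | 6-{[(tert-butyldimethylsilyl)oxy]methyl}-2-oxo-2H-pyran-4-yl 4-methylbenzenesulfonate | Cc1ccc(cc1)S(=O)(=O)OC1=CC(=O)OC(CO[Si](C)(C)C(C)(C)C)=C1 | intermediate
16 | 4-[6-(benzyloxy)-2,3,4-trimethoxyphenoxy]-6-{[(tert-butyldimethylsilyl)oxy]methyl}-2H-pyran-2-one | O=C1C=C(Oc2c(OCc3ccccc3)cc(OC)c(OC)c2OC)C=C(CO[Si](C)(C)C(C)(C)C)O1 | intermediate
17 | 4-[6-(benzyloxy)-2,3,4-trimethoxyphenoxy]-6-(hydroxymethyl)-2H-pyran-2-one | O=C1C=C(Oc2c(OCc3ccccc3)cc(OC)c(OC)c2OC)C=C(CO)O1 | intermediate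
18 | 2,4,6-trimethoxyphenol | COc1cc(OC)c(O)c(OC)c1 | starting material
19 | 6-{[(tert-butyldimethylsilyl)oxy]methyl}-4-(2,4,6-trimethoxyphenoxy)-2H-pyran-2-one | O=C1C=C(Oc2c(OC)cc(OC)cc2OC)C=C(CO[Si](C)(C)C(C)(C)C)O1 | intermediate
20 | 6-(hydroxymethyl)-4-(2,4,6-trimethoxyphenoxy)-2H-pyran-2-one | O=C1C=C(Oc2c(OC)cc(OC)cc2OC)C=C(CO)O1 | intermediate
21 | 4-[6-(benzyloxy)-2,3,4-trimethoxyphenoxy]-6-{[2-(3,5-dimethoxyphenoxy)-3,4,5-trimethoxyphenoxy]methyl}-2H-pyran-2-one | O=C1C=C(Oc2c(OCc3ccccc3)cc(OC)c(OC)c2OC)C=C(COc2cc(OC)c(OC)c(OC)c2Oc2cc(OC)cc(OC)c2)O1 | intermediate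
22 | methyl (2E)-3-[6-(benzyloxy)-2,3,4-trimethoxyphenoxy]-6-[2-(3,5-dimethoxyphenoxy)-3,4,5-trimethoxyphenoxy]-5-oxohex-2-enoate (not isolated) | COC(=O)/C=C(/Oc1c(OCc2ccccc2)cc(OC)c(OC)c1OC)CC(=O)COc1cc(OC)c(OC)c(OC)c1Oc1cc(OC)cc(OC)c1 | intermediate
23 | 5-[6-(benzyloxy)-2,3,4-trimethoxyphenoxy]-2-[2-(3,5-dimethoxyphenoxy)-3,4,5-trimethoxyphenoxy]benzene-1,3-diol (ring A–B–C–D tetramer; ring C diol) | COc1cc(OC)cc(Oc2c(Oc3c(O)cc(Oc4c(OCc5ccccc5)cc(OC)c(OC)c4OC)cc3O)cc(OC)c(OC)c2OC)c1 | intermediate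
24 | ring A–B–C–D tetramer benzyl ether (ring C 2,6-dimethoxy; ring D C2 benzyloxy) | COc1cc(OC)cc(Oc2c(Oc3c(OC)cc(Oc4c(OCc5ccccc5)cc(OC)c(OC)c4OC)cc3OC)cc(OC)c(OC)c2OC)c1 | intermediate
25 | ring A–B–C–D tetramer phenol (ring D C2 hydroxyl free) | COc1cc(OC)cc(Oc2c(Oc3c(OC)cc(Oc4c(O)cc(OC)c(OC)c4OC)cc3OC)cc(OC)c(OC)c2OC)c1 | intermediate
26 | second pyranone (ring D C2 oxygen of 25 on the 6-CH2; benzyl-protected ring F aryloxy on C4) | COc1cc(OC)cc(Oc2c(Oc3c(OC)cc(Oc4c(OCC5=CC(Oc6c(OCc7ccccc7)cc(OC)c(OC)c6OC)=CC(=O)O5)cc(OC)c(OC)c4OC)cc3OC)cc(OC)c(OC)c2OC)c1 | intermediate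
27 | ring-opened methyl (2E)-3-aryloxy-6-aryloxy-5-oxohex-2-enoate from 26 (not isolated) | COc1cc(OC)cc(Oc2c(Oc3c(OC)cc(Oc4c(OCC(=O)C/C(Oc5c(OCc6ccccc6)cc(OC)c(OC)c5OC)=C\C(=O)OC)cc(OC)c(OC)c4OC)cc3OC)cc(OC)c(OC)c2OC)c1 | intermediate
28 | ring A–F hexamer (ring E diol; ring F C2 benzyloxy) | COc1cc(OC)cc(Oc2c(Oc3c(OC)cc(Oc4c(Oc5c(O)cc(Oc6c(OCc7ccccc7)cc(OC)c(OC)c6OC)cc5O)cc(OC)c(OC)c4OC)cc3OC)cc(OC)c(OC)c2OC)c1 | intermediate
29 | ring A–F hexamer benzyl ether (ring E 2,6-dimethoxy; ring F C2 benzyloxy) | COc1cc(OC)cc(Oc2c(Oc3c(OC)cc(Oc4c(Oc5c(OC)cc(Oc6c(OCc7ccccc7)cc(OC)c(OC)c6OC)cc5OC)cc(OC)c(OC)c4OC)cc3OC)cc(OC)c(OC)c2OC)c1 | intermediate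
30 | ring A–F hexamer phenol (ring F C2 hydroxyl free) | COc1cc(OC)cc(Oc2c(Oc3c(OC)cc(Oc4c(Oc5c(OC)cc(Oc6c(O)cc(OC)c(OC)c6OC)cc5OC)cc(OC)c(OC)c4OC)cc3OC)cc(OC)c(OC)c2OC)c1 | intermediate
31 | third pyranone (ring F C2 oxygen of 30 on the 6-CH2; 2,4,6-trimethoxyphenoxy on C4) | COc1cc(OC)cc(Oc2c(Oc3c(OC)cc(Oc4c(Oc5c(OC)cc(Oc6c(OCC7=CC(Oc8c(OC)cc(OC)cc8OC)=CC(=O)O7)cc(OC)c(OC)c6OC)cc5OC)cc(OC)c(OC)c4OC)cc3OC)cc(OC)c(OC)c2OC)c1 | intermediate
32 | ring-opened methyl (2E)-3-aryloxy-6-aryloxy-5-oxohex-2-enoate from 31 (not isolated) | COc1cc(OC)cc(Oc2c(Oc3c(OC)cc(Oc4c(Oc5c(OC)cc(Oc6c(OCC(=O)C/C(Oc7c(OC)cc(OC)cc7OC)=C\C(=O)OC)cc(OC)c(OC)c6OC)cc5OC)cc(OC)c(OC)c4OC)cc3OC)cc(OC)c(OC)c2OC)c1 | intermediate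
33 | ring A–H octamer (ring G diol; eighteen methyl ethers) | COc1cc(OC)cc(Oc2c(Oc3c(OC)cc(Oc4c(Oc5c(OC)cc(Oc6c(Oc7c(O)cc(Oc8c(OC)cc(OC)cc8OC)cc7O)cc(OC)c(OC)c6OC)cc5OC)cc(OC)c(OC)c4OC)cc3OC)cc(OC)c(OC)c2OC)c1 | intermediate
34 | CNP0319661.0 | Oc1cc(O)cc(Oc2c(Oc3c(O)cc(Oc4c(Oc5c(O)cc(Oc6c(Oc7c(O)cc(Oc8c(O)cc(O)cc8O)cc7O)cc(O)c(O)c6O)cc5O)cc(O)c(O)c4O)cc3O)cc(O)c(O)c2O)c1 | target

**Step count and risks**

Total step count: 22. Longest linear sequence: 16 steps (steps 3, 4, 5, 8, 9 and 12 to 22).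

Steps most likely to fail (all three bear the label; each fallback replaces the pyranone closure by copper-catalysed ether coupling of a ready-made benzene ring):

Step 13. Methoxide may add to pyranone C4 and expel the ring D phenoxide (vinylogous transesterification), or the open keto ester may relactonise faster than it closes on carbon. The fallback sets out from 5 and comes back at 25, so steps 12 to 15 are not needed. Ullmann coupling of 5 with commercial 4-bromo-3,5-dimethoxybenzaldehyde (CuI, N,N-dimethylglycine, Cs2CO3, dioxane, 100 °C; the para-formyl group activates the bromide) should give the ring A–B–C aldehyde F1. Baeyer–Villiger oxidation with mCPBA should give the ring A–B–C formate F2, and methanolysis the ring A–B–C phenol F3, whose hydroxyl sits on ring C C4. A second Ullmann coupling, now with 2, should give the ring A–B–C–D aldehyde F4, mCPBA oxidation the ring A–B–C–D formate F5, and methanolysis of this formate is 25.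

Step 17. The same aryloxide expulsion or stalling at the keto ester may occur, made worse by lower solubility and slower enolisation next to the bulkier tetramer. The fallback sets out from 25 and comes back at 30, so steps 16 to 19 are not needed. Ullmann coupling of 25 with 4-bromo-3,5-dimethoxybenzaldehyde should give the ring A–E aldehyde F6, mCPBA oxidation the ring A–E formate F7, and methanolysis the ring A–E phenol F8. Ullmann coupling of this phenol with 2 should give the ring A–F aldehyde F9, mCPBA oxidation the ring A–F formate F10, and methanolysis of this formate is 30.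

Step 21. Expulsion of the 2,4,6-trimethoxyphenoxide by methoxide or incomplete closure on the largest substrate may occur. The fallback sets out from 30 and comes back at 34, so steps 20 to 22 are replaced. Ullmann coupling of 30 with 4-bromo-3,5-dimethoxybenzaldehyde should give the ring A–G aldehyde F11, mCPBA oxidation the ring A–G formate F12, and methanolysis the ring A–G phenol F13. A second coupling with 4-bromo-3,5-dimethoxybenzaldehyde should give the octamer aldehyde F14, in which the new 4-formyl-2,6-dimethoxyphenyl group is ring H. mCPBA oxidation should give the octamer formate F15, and methanolysis the octamer phenol F16 (ring H C4 hydroxyl free, nineteen methyl ethers). BBr3 under the conditions of step 22 should then give 34.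

**Further compounds**

F1 | step 13 | ring A–B–C aldehyde | COc1cc(OC)cc(Oc2c(Oc3c(OC)cc(C=O)cc3OC)cc(OC)c(OC)c2OC)c1
F2 | step 13 | ring A–B–C formate | COc1cc(OC)cc(Oc2c(Oc3c(OC)cc(OC=O)cc3OC)cc(OC)c(OC)c2OC)c1
F3 | step 13 | ring A–B–C phenol | COc1cc(OC)cc(Oc2c(Oc3c(OC)cc(O)cc3OC)cc(OC)c(OC)c2OC)c1
F4 | step 13 | ring A–B–C–D aldehyde | COc1cc(OC)cc(Oc2c(Oc3c(OC)cc(Oc4c(C=O)cc(OC)c(OC)c4OC)cc3OC)cc(OC)c(OC)c2OC)c1
F5 | step 13 | ring A–B–C–D formate | COc1cc(OC)cc(Oc2c(Oc3c(OC)cc(Oc4c(OC=O)cc(OC)c(OC)c4OC)cc3OC)cc(OC)c(OC)c2OC)c1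
F6 | step 17 | ring A–E aldehyde | COc1cc(OC)cc(Oc2c(Oc3c(OC)cc(Oc4c(Oc5c(OC)cc(C=O)cc5OC)cc(OC)c(OC)c4OC)cc3OC)cc(OC)c(OC)c2OC)c1
F7 | step 17 | ring A–E formate | COc1cc(OC)cc(Oc2c(Oc3c(OC)cc(Oc4c(Oc5c(OC)cc(OC=O)cc5OC)cc(OC)c(OC)c4OC)cc3OC)cc(OC)c(OC)c2OC)c1
F8 | step 17 | ring A–E phenol | COc1cc(OC)cc(Oc2c(Oc3c(OC)cc(Oc4c(Oc5c(OC)cc(O)cc5OC)cc(OC)c(OC)c4OC)cc3OC)cc(OC)c(OC)c2OC)c1
F9 | step 17 | ring A–F aldehyde | COc1cc(OC)cc(Oc2c(Oc3c(OC)cc(Oc4c(Oc5c(OC)cc(Oc6c(C=O)cc(OC)c(OC)c6OC)cc5OC)cc(OC)c(OC)c4OC)cc3OC)cc(OC)c(OC)c2OC)c1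
F10 | step 17 | ring A–F formate | COc1cc(OC)cc(Oc2c(Oc3c(OC)cc(Oc4c(Oc5c(OC)cc(Oc6c(OC=O)cc(OC)c(OC)c6OC)cc5OC)cc(OC)c(OC)c4OC)cc3OC)cc(OC)c(OC)c2OC)c1
F11 | step 21 | ring A–G aldehyde | COc1cc(OC)cc(Oc2c(Oc3c(OC)cc(Oc4c(Oc5c(OC)cc(Oc6c(Oc7c(OC)cc(C=O)cc7OC)cc(OC)c(OC)c6OC)cc5OC)cc(OC)c(OC)c4OC)cc3OC)cc(OC)c(OC)c2OC)c1
F12 | step 21 | ring A–G formate | COc1cc(OC)cc(Oc2c(Oc3c(OC)cc(Oc4c(Oc5c(OC)cc(Oc6c(Oc7c(OC)cc(OC=O)cc7OC)cc(OC)c(OC)c6OC)cc5OC)cc(OC)c(OC)c4OC)cc3OC)cc(OC)c(OC)c2OC)c1
F13 | step 21 | ring A–G phenol | COc1cc(OC)cc(Oc2c(Oc3c(OC)cc(Oc4c(Oc5c(OC)cc(Oc6c(Oc7c(OC)cc(O)cc7OC)cc(OC)c(OC)c6OC)cc5OC)cc(OC)c(OC)c4OC)cc3OC)cc(OC)c(OC)c2OC)c1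
F14 | step 21 | octamer aldehyde | COc1cc(OC)cc(Oc2c(Oc3c(OC)cc(Oc4c(Oc5c(OC)cc(Oc6c(Oc7c(OC)cc(Oc8c(OC)cc(C=O)cc8OC)cc7OC)cc(OC)c(OC)c6OC)cc5OC)cc(OC)c(OC)c4OC)cc3OC)cc(OC)c(OC)c2OC)c1
F15 | step 21 | octamer formate | COc1cc(OC)cc(Oc2c(Oc3c(OC)cc(Oc4c(Oc5c(OC)cc(Oc6c(Oc7c(OC)cc(Oc8c(OC)cc(OC=O)cc8OC)cc7OC)cc(OC)c(OC)c6OC)cc5OC)cc(OC)c(OC)c4OC)cc3OC)cc(OC)c(OC)c2OC)c1
F16 | step 21 | octamer phenol | COc1cc(OC)cc(Oc2c(Oc3c(OC)cc(Oc4c(Oc5c(OC)cc(Oc6c(Oc7c(OC)cc(Oc8c(OC)cc(O)cc8OC)cc7OC)cc(OC)c(OC)c6OC)cc5OC)cc(OC)c(OC)c4OC)cc3OC)cc(OC)c(OC)c2OC)c1
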